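## Retrosynthetic overview

- The strategy rests on one feature: the carbonyl carbon C4 of the γ-pyranone ring C is bonded to C4a of ring A, and ring A carries oxygen at C5, C6, C7 and C8a. The C4–C4a bond is therefore made last, by intramolecular Friedel–Crafts acylation of a 3-aryloxy-2-benzyloxyacrylic acid (23 → 25). Ring C is the only ring built; rings A and B are bought.
- The O1–C2 bond comes from palladium-catalysed C–O coupling of enol triflate 15 with the mirror-symmetric phenol 21. The C2–C3–C4 unit comes from a Claisen condensation of the ring B acyl imidazolide with ethyl benzyloxyacetate.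
- The ring B side chain is attached by B-alkyl Suzuki coupling of an aryl bromide with the 9-BBN adduct of alkene 4. The single stereocentre comes from the (R)-Roche ester.
- Phenol 21 is made from 3,5-dihydroxy-4-methoxybenzoic acid by benzylation, reduction, oxidation and Baeyer–Villiger oxidation.
- End game: chelation-directed removal of the 5-O-benzyl group, methylation of the 5-hydroxyl, then hydrogenolysis of the remaining benzyl ethers.

Key step: step 15

Assumption: compounds 15, 22 and 23 are drawn as the E isomers (ester or acid cis to the oxygen on C3 of the propenoate), as expected from a chelated enolate and a stereoretentive coupling. A Z component is tolerated because the geometry can equilibrate in step 15.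

## Route

Step 1
Reactants: 1 methyl (2R)-3-hydroxy-2-methylpropanoate
Product: 2 methyl (2R)-3-(benzyloxy)-2-methylpropanoate
Conditions: BnOC(=NH)CCl3, TfOH (cat.), CH2Cl2/cyclohexane, 0 °C → rt
Reagents that add atoms: benzyl 2,2,2-trichloroacetimidate, ClC(Cl)(Cl)C(=N)OCc1ccccc1
Why: Acid-catalysed O-benzylation with the trichloroacetimidate needs no base, so the epimerisable centre alpha to the ester should be untouched.

Step 2
Reactants: 2 methyl (2R)-3-(benzyloxy)-2-methylpropanoate
Product: 3 (2R)-3-(benzyloxy)-2-methylpropanal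
Conditions: iBu2AlH (DIBAL-H, 1.1 equiv), CH2Cl2, −78 °C; aq. potassium sodium tartrate
Reagents that add atoms: none
Why: Partial ester reduction with one equivalent of hydride at −78 °C should stop at the aluminium hemiacetal, which is stabilised by chelation to the β-benzyloxy oxygen; the aldehyde is used crude at once to keep the α-centre intact.

Step 3
Reactants: 3 (2R)-3-(benzyloxy)-2-methylpropanal
Product: 4 ({[(2S)-2-methylbut-3-en-1-yl]oxy}methyl)benzene
Conditions: Ph3PCH3Br, KN(SiMe3)2, THF, 0 °C; then 3, −78 → 0 °C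
Reagents that add atoms: methyltriphenylphosphonium bromide, C[P+](c1ccccc1)(c1ccccc1)c1ccccc1.[Br-]
Why: Wittig methylenation with the non-stabilised ylide at low temperature should outpace enolisation of the aldehyde; the descriptor changes from R to S only through the priority rules, not by inversion.

Step 4
Reactants: 5 methyl 3-bromo-4-hydroxybenzoate
Product: 6 methyl 4-(benzyloxy)-3-bromobenzoate
Conditions: BnBr, K2CO3, DMF, rt
Reagents that add atoms: benzyl bromide, BrCc1ccccc1
Why: Williamson etherification of an acidic phenol.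

Step 5
Reactants: 4 ({[(2S)-2-methylbut-3-en-1-yl]oxy}methyl)benzene; 6 methyl 4-(benzyloxy)-3-bromobenzoate
Product: 8 methyl 4-(benzyloxy)-3-[(3S)-4-(benzyloxy)-3-methylbutyl]benzoate, via B-alkyl-9-BBN adduct 7 (not isolated)
Conditions: 9-BBN, THF, 0 °C → rt; then 6, PdCl2(dppf) (5 mol %), aq. K3PO4, DMF, 60 °C
Reagents that add atoms: none
Why: Anti-Markovnikov hydroboration of the terminal alkene followed by B-alkyl Suzuki–Miyaura coupling forms the aryl–CH2 bond; the stereocentre is not at a reacting carbon and is carried through.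

Step 6
Reactants: 8 methyl 4-(benzyloxy)-3-[(3S)-4-(benzyloxy)-3-methylbutyl]benzoate
Product: 9 4-(benzyloxy)-3-[(3S)-4-(benzyloxy)-3-methylbutyl]benzoic acid
Conditions: LiOH, THF/MeOH/H2O, 50 °C; then 1 M HCl
Reagents that add atoms: lithium hydroxide, [Li+].[OH-]
Why: Saponification of a methyl benzoate; the benzyl ethers are inert to hydroxide.

Step 7
Reactants: 9 4-(benzyloxy)-3-[(3S)-4-(benzyloxy)-3-methylbutyl]benzoic acid; 10 ethyl 2-(benzyloxy)acetate
Product: 13 ethyl 2-(benzyloxy)-3-{4-(benzyloxy)-3-[(3S)-4-(benzyloxy)-3-methylbutyl]phenyl}-3-oxopropanoate, via acyl imidazolide 11 (not isolated), via lithium enolate 12 (not isolated)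
Conditions: 9, CDI, THF, rt; 10, LiN(SiMe3)2 (3.3 equiv each), THF, −78 °C; combine, −78 → −40 °C; aq. NH4Cl
Reagents that add atoms: none
Why: Crossed Claisen condensation of a non-enolisable acyl imidazolide with an ester enolate; excess enolate absorbs the imidazole N–H and the acidic β-keto ester product.

Step 8
Reactants: 13 ethyl 2-(benzyloxy)-3-{4-(benzyloxy)-3-[(3S)-4-(benzyloxy)-3-methylbutyl]phenyl}-3-oxopropanoate
Product: 15 ethyl (2E)-2-(benzyloxy)-3-{4-(benzyloxy)-3-[(3S)-4-(benzyloxy)-3-methylbutyl]phenyl}-3-[(trifluoromethanesulfonyl)oxy]prop-2-enoate, via sodium enolate 14 (not isolated)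
Conditions: NaH, THF, 0 °C; PhNTf2, 0 °C → rt
Reagents that add atoms: N-phenylbis(trifluoromethanesulfonimide), O=S(=O)(N(c1ccccc1)S(=O)(=O)C(F)(F)F)C(F)(F)F
Why: O-Sulfonylation of the sodium-chelated β-keto ester enolate should give the enol triflate with the triflate cis to the ester.

Step 9
Reactants: 16 3,5-dihydroxy-4-methoxybenzoic acid
Product: 17 benzyl 3,5-bis(benzyloxy)-4-methoxybenzoate
Conditions: BnBr (3.5 equiv), K2CO3, DMF, 60 °C
Reagents that add atoms: benzyl bromide, BrCc1ccccc1
Why: Exhaustive alkylation of both phenols and the carboxylate (Williamson etherification and ester alkylation).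

Step 10
Reactants: 17 benzyl 3,5-bis(benzyloxy)-4-methoxybenzoate
Product: 18 [3,5-bis(benzyloxy)-4-methoxyphenyl]methanol
Conditions: LiAlH4, THF, 0 °C
Reagents that add atoms: none
Why: Hydride reduction of the benzyl ester to the primary alcohol; aryl benzyl ethers are stable to LiAlH4.

Step 11
Reactants: 18 [3,5-bis(benzyloxy)-4-methoxyphenyl]methanol
Product: 19 3,5-bis(benzyloxy)-4-methoxybenzaldehyde
Conditions: MnO2, CH2Cl2, rt
Reagents that add atoms: none
Why: Selective oxidation of a benzylic alcohol that stops at the aldehyde.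

Step 12
Reactants: 19 3,5-bis(benzyloxy)-4-methoxybenzaldehyde
Product: 21 3,5-bis(benzyloxy)-4-methoxyphenol, via aryl formate 20 (not isolated)
Conditions: mCPBA, CH2Cl2, 0 °C → rt; aq. NaHCO3 wash; K2CO3 (cat.), MeOH, rt
Reagents that add atoms: 3-chloroperoxybenzoic acid, OOC(=O)c1cccc(Cl)c1
Why: Baeyer–Villiger (Dakin-type) oxidation in which the electron-rich aryl group with a para-methoxy substituent migrates, followed by methanolysis of the formate.

Step 13
Reactants: 15 ethyl (2E)-2-(benzyloxy)-3-{4-(benzyloxy)-3-[(3S)-4-(benzyloxy)-3-methylbutyl]phenyl}-3-[(trifluoromethanesulfonyl)oxy]prop-2-enoate; 21 3,5-bis(benzyloxy)-4-methoxyphenol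
Product: 22 ethyl (2E)-2-(benzyloxy)-3-[3,5-bis(benzyloxy)-4-methoxyphenoxy]-3-{4-(benzyloxy)-3-[(3S)-4-(benzyloxy)-3-methylbutyl]phenyl}prop-2-enoate
Conditions: Pd2(dba)3 (2.5 mol %), tBuXPhos (6 mol %), K3PO4, toluene, 80 °C
Reagents that add atoms: none
Why: Palladium-catalysed C–O cross-coupling of an alkenyl triflate with a phenol (Buchwald–Hartwig-type etherification) forms the O1–C2 bond with retention of geometry, and is chosen because the tetrasubstituted, α-alkoxy-substituted acrylate is a poor acceptor for uncatalysed addition–elimination and free phenoxide could attack the sulfonyl group instead.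

Step 14
Reactants: 22 ethyl (2E)-2-(benzyloxy)-3-[3,5-bis(benzyloxy)-4-methoxyphenoxy]-3-{4-(benzyloxy)-3-[(3S)-4-(benzyloxy)-3-methylbutyl]phenyl}prop-2-enoate
Product: 23 (2E)-2-(benzyloxy)-3-[3,5-bis(benzyloxy)-4-methoxyphenoxy]-3-{4-(benzyloxy)-3-[(3S)-4-(benzyloxy)-3-methylbutyl]phenyl}prop-2-enoic acid
Conditions: LiOH, THF/MeOH/H2O, 40 °C; then 1 M HCl, 0 °C
Reagents that add atoms: lithium hydroxide, [Li+].[OH-]
Why: Saponification as used classically for 3-aryloxycinnamic esters; the α-alkoxy donor disfavours hydroxide attack at C3, and cold, brief acidification protects the aryl enol ether.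

Step 15
Reactants: 23 (2E)-2-(benzyloxy)-3-[3,5-bis(benzyloxy)-4-methoxyphenoxy]-3-{4-(benzyloxy)-3-[(3S)-4-(benzyloxy)-3-methylbutyl]phenyl}prop-2-enoic acid
Product: 25 3,5,7-tris(benzyloxy)-2-{4-(benzyloxy)-3-[(3S)-4-(benzyloxy)-3-methylbutyl]phenyl}-6-methoxy-4H-chromen-4-one, via mixed trifluoroacetic anhydride 24 (not isolated)
Conditions: TFAA (2.5 equiv), CH2Cl2, 0 °C → rt
Reagents that add atoms: none
Why: TFAA converts the acid into the mixed anhydride 24, whose acylium-like carbon (the future C4) is attacked by the ring A carbon ortho to the ether oxygen (the future C4a), and loss of a proton restores aromaticity; this is the intramolecular Friedel–Crafts acylation long used to turn 3-aryloxyacrylic and 3-aryloxycinnamic acids into chromones and flavones. Ring C closes as a six-membered ring, 6-exo at the acylium carbon and 6-endo with respect to the arene, through the planar conjugated array O1–C2=C3–C4. No stereocentre is formed. Regiochemistry on ring A needs no control, because the 3,5-bis(benzyloxy)-4-methoxyphenoxy ring is mirror-symmetric and its two ortho carbons, each ortho to one benzyloxy group and para to the other, are equivalent and strongly activated. Closure onto ring B (to an indenone) or onto the benzyl ring of the C3 ether is disfavoured by the much higher nucleophilicity of the trioxygenated ring A, and in the delocalised acylium/oxocarbenium ion the C2–C3 bond has single-bond character, so any Z isomer can turn into the reactive E geometry. The anhydride activation uses no mineral or Lewis acid, so the five benzyl ethers and the aryl enol ether should survive.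

Step 16
Reactants: 25 3,5,7-tris(benzyloxy)-2-{4-(benzyloxy)-3-[(3S)-4-(benzyloxy)-3-methylbutyl]phenyl}-6-methoxy-4H-chromen-4-one
Product: 26 3,7-bis(benzyloxy)-2-{4-(benzyloxy)-3-[(3S)-4-(benzyloxy)-3-methylbutyl]phenyl}-5-hydroxy-6-methoxy-4H-chromen-4-one
Conditions: MgBr2·OEt2 (3 equiv), toluene/Et2O, rt → 60 °C; then 1 M HCl
Reagents that add atoms: none
Why: Chelation-assisted ether cleavage, in which magnesium bound between the C4 carbonyl and the peri 5-oxygen (six-membered chelate) activates that benzyl group alone for attack by bromide.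

Step 17
Reactants: 26 3,7-bis(benzyloxy)-2-{4-(benzyloxy)-3-[(3S)-4-(benzyloxy)-3-methylbutyl]phenyl}-5-hydroxy-6-methoxy-4H-chromen-4-one
Product: 27 3,7-bis(benzyloxy)-2-{4-(benzyloxy)-3-[(3S)-4-(benzyloxy)-3-methylbutyl]phenyl}-5,6-dimethoxy-4H-chromen-4-one
Conditions: MeI, K2CO3, DMF, 50 °C
Reagents that add atoms: iodomethane, CI
Why: Williamson methylation of the only free hydroxyl; the hydrogen-bonded 5-OH needs warming but has no competitor.

Step 18
Reactants: 27 3,7-bis(benzyloxy)-2-{4-(benzyloxy)-3-[(3S)-4-(benzyloxy)-3-methylbutyl]phenyl}-5,6-dimethoxy-4H-chromen-4-one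
Product: 28 3,7-dihydroxy-2-{4-hydroxy-3-[(3S)-4-hydroxy-3-methylbutyl]phenyl}-5,6-dimethoxy-4H-chromen-4-one
Conditions: H2 (1 atm), Pd(OH)2/C, EtOAc/MeOH, rt
Reagents that add atoms: none
Why: Catalytic hydrogenolysis should remove the three aryl benzyl ethers and the primary alkyl benzyl ether, while the flavonol C2=C3 bond and the methyl ethers are not reduced under these conditions.

## Compound list

1 | methyl (2R)-3-hydroxy-2-methylpropanoate | COC(=O)[C@H](C)CO | starting material
2 | methyl (2R)-3-(benzyloxy)-2-methylpropanoate | COC(=O)[C@H](C)COCc1ccccc1 | intermediate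
3 | (2R)-3-(benzyloxy)-2-methylpropanal | O=C[C@H](C)COCc1ccccc1 | intermediate
4 | ({[(2S)-2-methylbut-3-en-1-yl]oxy}methyl)benzene | C=C[C@H](C)COCc1ccccc1 | intermediate
5 | methyl 3-bromo-4-hydroxybenzoate | COC(=O)c1ccc(O)c(Br)c1 | starting material
6 | methyl 4-(benzyloxy)-3-bromobenzoate | COC(=O)c1ccc(OCc2ccccc2)c(Br)c1 | intermediate
7 | 9-[(3S)-4-(benzyloxy)-3-methylbutyl]-9-borabicyclo[3.3.1]nonane | B1(CC[C@H](C)COCc2ccccc2)C2CCCC1CCC2 | intermediate
8 | methyl 4-(benzyloxy)-3-[(3S)-4-(benzyloxy)-3-methylbutyl]benzoate | COC(=O)c1ccc(OCc2ccccc2)c(CC[C@H](C)COCc2ccccc2)c1 | intermediate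
9 | 4-(benzyloxy)-3-[(3S)-4-(benzyloxy)-3-methylbutyl]benzoic acid | OC(=O)c1ccc(OCc2ccccc2)c(CC[C@H](C)COCc2ccccc2)c1 | intermediate
10 | ethyl 2-(benzyloxy)acetate | CCOC(=O)COCc1ccccc1 | starting material
11 | {4-(benzyloxy)-3-[(3S)-4-(benzyloxy)-3-methylbutyl]phenyl}(1H-imidazol-1-yl)methanone | O=C(n1ccnc1)c1ccc(OCc2ccccc2)c(CC[C@H](C)COCc2ccccc2)c1 | intermediate
12 | lithium 2-(benzyloxy)-1-ethoxyethen-1-olate | [Li+].CCOC([O-])=COCc1ccccc1 | intermediate
13 | ethyl 2-(benzyloxy)-3-{4-(benzyloxy)-3-[(3S)-4-(benzyloxy)-3-methylbutyl]phenyl}-3-oxopropanoate (both C2 epimers, in equilibrium through the enol) | CCOC(=O)C(OCc1ccccc1)C(=O)c1ccc(OCc2ccccc2)c(CC[C@H](C)COCc2ccccc2)c1 | intermediate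
14 | sodium enolate of 13 (enolate oxygen cis to the ester) | [Na+].CCOC(=O)/C(OCc1ccccc1)=C(\[O-])c1ccc(OCc2ccccc2)c(CC[C@H](C)COCc2ccccc2)c1 | intermediate
15 | ethyl (2E)-2-(benzyloxy)-3-{4-(benzyloxy)-3-[(3S)-4-(benzyloxy)-3-methylbutyl]phenyl}-3-[(trifluoromethanesulfonyl)oxy]prop-2-enoate | CCOC(=O)/C(OCc1ccccc1)=C(\OS(=O)(=O)C(F)(F)F)c1ccc(OCc2ccccc2)c(CC[C@H](C)COCc2ccccc2)c1 | intermediate
16 | 3,5-dihydroxy-4-methoxybenzoic acid | COc1c(O)cc(C(=O)O)cc1O | starting material
17 | benzyl 3,5-bis(benzyloxy)-4-methoxybenzoate | COc1c(OCc2ccccc2)cc(C(=O)OCc2ccccc2)cc1OCc1ccccc1 | intermediate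
18 | [3,5-bis(benzyloxy)-4-methoxyphenyl]methanol | COc1c(OCc2ccccc2)cc(CO)cc1OCc1ccccc1 | intermediate
19 | 3,5-bis(benzyloxy)-4-methoxybenzaldehyde | COc1c(OCc2ccccc2)cc(C=O)cc1OCc1ccccc1 | intermediate
20 | 3,5-bis(benzyloxy)-4-methoxyphenyl formate | COc1c(OCc2ccccc2)cc(OC=O)cc1OCc1ccccc1 | intermediate
21 | 3,5-bis(benzyloxy)-4-methoxyphenol | COc1c(OCc2ccccc2)cc(O)cc1OCc1ccccc1 | intermediate
22 | ethyl (2E)-2-(benzyloxy)-3-[3,5-bis(benzyloxy)-4-methoxyphenoxy]-3-{4-(benzyloxy)-3-[(3S)-4-(benzyloxy)-3-methylbutyl]phenyl}prop-2-enoate | CCOC(=O)/C(OCc1ccccc1)=C(\Oc1cc(OCc2ccccc2)c(OC)c(OCc2ccccc2)c1)c1ccc(OCc2ccccc2)c(CC[C@H](C)COCc2ccccc2)c1 | intermediate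
23 | (2E)-2-(benzyloxy)-3-[3,5-bis(benzyloxy)-4-methoxyphenoxy]-3-{4-(benzyloxy)-3-[(3S)-4-(benzyloxy)-3-methylbutyl]phenyl}prop-2-enoic acid | OC(=O)/C(OCc1ccccc1)=C(\Oc1cc(OCc2ccccc2)c(OC)c(OCc2ccccc2)c1)c1ccc(OCc2ccccc2)c(CC[C@H](C)COCc2ccccc2)c1 | intermediate
24 | mixed anhydride of 23 with trifluoroacetic acid | FC(F)(F)C(=O)OC(=O)/C(OCc1ccccc1)=C(\Oc1cc(OCc2ccccc2)c(OC)c(OCc2ccccc2)c1)c1ccc(OCc2ccccc2)c(CC[C@H](C)COCc2ccccc2)c1 | intermediate
25 | 3,5,7-tris(benzyloxy)-2-{4-(benzyloxy)-3-[(3S)-4-(benzyloxy)-3-methylbutyl]phenyl}-6-methoxy-4H-chromen-4-one | COc1c(OCc2ccccc2)cc2oc(-c3ccc(OCc4ccccc4)c(CC[C@H](C)COCc4ccccc4)c3)c(OCc3ccccc3)c(=O)c2c1OCc1ccccc1 | intermediate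
26 | 3,7-bis(benzyloxy)-2-{4-(benzyloxy)-3-[(3S)-4-(benzyloxy)-3-methylbutyl]phenyl}-5-hydroxy-6-methoxy-4H-chromen-4-one | COc1c(OCc2ccccc2)cc2oc(-c3ccc(OCc4ccccc4)c(CC[C@H](C)COCc4ccccc4)c3)c(OCc3ccccc3)c(=O)c2c1O | intermediate
27 | 3,7-bis(benzyloxy)-2-{4-(benzyloxy)-3-[(3S)-4-(benzyloxy)-3-methylbutyl]phenyl}-5,6-dimethoxy-4H-chromen-4-one | COc1c(OCc2ccccc2)cc2oc(-c3ccc(OCc4ccccc4)c(CC[C@H](C)COCc4ccccc4)c3)c(OCc3ccccc3)c(=O)c2c1OC | intermediate
28 | 3,7-dihydroxy-2-{4-hydroxy-3-[(3S)-4-hydroxy-3-methylbutyl]phenyl}-5,6-dimethoxy-4H-chromen-4-one | COc1c(O)cc2oc(-c3ccc(O)c(CC[C@H](C)CO)c3)c(O)c(=O)c2c1OC | target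

## Summary

Total step count: 18.
Longest linear sequence: 13 steps (steps 1–3, 5–8, 13–18).

Steps most likely to fail:

1. Step 15 (key step). The donor-stabilised mixed anhydride may ionise slowly, so that acid-promoted loss of benzyl groups, hydrolysis of the aryl enol ether or intermolecular trifluoroacetylation of ring A take over. The fallback reverses the polarity of the same C4–C4a bond formation and sets out from ester 22. Bromination of ring A ortho to the ether oxygen (NBS, MeCN, 0 °C) should give ethyl (2E)-2-(benzyloxy)-3-[3,5-bis(benzyloxy)-2-bromo-4-methoxyphenoxy]-3-{4-(benzyloxy)-3-[(3S)-4-(benzyloxy)-3-methylbutyl]phenyl}prop-2-enoate F1. Bromine–lithium exchange (n-BuLi, THF, −100 °C) and intramolecular acyl substitution at the ethyl ester (Parham cyclisation) would then close ring C without acid and come back to the route at 25. This needs the E geometry that the stereoretentive coupling is expected to deliver.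

2. Step 13. The triflyl group may be transferred to the phenoxide by attack at sulfur, or reductive elimination at the tetrasubstituted alkenylpalladium may be slow. The fallback changes the electrophile and the mechanism and sets out from β-keto ester 13. Vilsmeier-type chlorination ((COCl)2, DMF, CH2Cl2) should give ethyl 2-(benzyloxy)-3-{4-(benzyloxy)-3-[(3S)-4-(benzyloxy)-3-methylbutyl]phenyl}-3-chloroprop-2-enoate F2, usable as either alkene isomer. This chloride cannot transfer a sulfonyl group. Heating it with phenol 21 and Cs2CO3 in DMF (uncatalysed addition–elimination, as in the classical β-chlorocrotonate/phenoxide reaction) would come back to the route at 22.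

3. Step 16. Site selectivity between the 5-O-benzyl group (six-membered chelate) and the 3-O-benzyl group (five-membered chelate) may be poor, or conversion incomplete. The fallback gives up selective cleavage in favour of selective re-protection and sets out from 25. Both chelating ethers are cleaved with BCl3 (2.2 equiv, CH2Cl2, −78 °C) to 7-(benzyloxy)-2-{4-(benzyloxy)-3-[(3S)-4-(benzyloxy)-3-methylbutyl]phenyl}-3,5-dihydroxy-6-methoxy-4H-chromen-4-one F3. The more acidic, non-chelated 3-hydroxyl is then benzylated alone (BnBr 1 equiv, K2CO3, acetone, rt), the hydrogen-bonded 5-hydroxyl staying free, which comes back to the route at 26.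

## Further compounds

F1 | step 15 | ethyl (2E)-2-(benzyloxy)-3-[3,5-bis(benzyloxy)-2-bromo-4-methoxyphenoxy]-3-{4-(benzyloxy)-3-[(3S)-4-(benzyloxy)-3-methylbutyl]phenyl}prop-2-enoate | CCOC(=O)/C(OCc1ccccc1)=C(\Oc1cc(OCc2ccccc2)c(OC)c(OCc2ccccc2)c1Br)c1ccc(OCc2ccccc2)c(CC[C@H](C)COCc2ccccc2)c1
F2 | step 13 | ethyl 2-(benzyloxy)-3-{4-(benzyloxy)-3-[(3S)-4-(benzyloxy)-3-methylbutyl]phenyl}-3-chloroprop-2-enoate (alkene geometry not defined) | CCOC(=O)C(OCc1ccccc1)=C(Cl)c1ccc(OCc2ccccc2)c(CC[C@H](C)COCc2ccccc2)c1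
F3 | step 16 | 7-(benzyloxy)-2-{4-(benzyloxy)-3-[(3S)-4-(benzyloxy)-3-methylbutyl]phenyl}-3,5-dihydroxy-6-methoxy-4H-chromen-4-one | COc1c(OCc2ccccc2)cc2oc(-c3ccc(OCc4ccccc4)c(CC[C@H](C)COCc4ccccc4)c3)c(O)c(=O)c2c1O
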